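**Retrosynthetic overview**

1. Schizolaenone C (22) comes from its ring B bis-silyl ether 21 by desilylation.
2. 21 comes from the open-chain (S)-δ-hydroxy-β-diketone 18 that ends in a 5-geranyl dioxinone. In one flask ring C closes first by cyclodehydration (C2–O bond kept, O1 fixed on C8a), then ring A closes by dioxinone retro-[4+2] → acylketene → 6π closure (C4a–C5) → enolisation.
3. 18 comes from keto-dioxinone 15 (dianion, C4a) and (S)-β-hydroxy ester 6 (C4) by Claisen condensation.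
4. 6 comes from aryl β-keto ester 5 by asymmetric transfer hydrogenation (sets the only stereocentre); 5 comes from methyl 3,5-dihydroxybenzoate 1 and ethyl acetate 3.
5. 15 comes from 5-geranyl dioxinone 12 (γ-acetylation), made from 5-iodo dioxinone 8 and geranyl chloride 9 (Negishi coupling). Ring B is bought; ring C, then ring A, form in step 8.

Assumption: 18 is drawn as the open-chain keto form although it will equilibrate with enol and hemiketal tautomers; any 19 formed on handling is carried into step 8, where it is an intermediate anyway.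

**Route**

Step 1
Reactants: 1 methyl 3,5-dihydroxybenzoate
Product: 2 methyl 3,5-bis[(tert-butyldimethylsilyl)oxy]benzoate
Conditions: TBSCl (2.4 equiv), imidazole (5 equiv), DMF, 23 °C, 12 h
Reagents that add atoms: tert-butyldimethylsilyl chloride, CC(C)(C)[Si](C)(C)Cl
Why: Imidazole-promoted silyl ether formation masks both phenols for the enolate and ketene chemistry that follows; no stereocentre is involved.

Step 2
Reactants: 2 methyl 3,5-bis[(tert-butyldimethylsilyl)oxy]benzoate; 3 ethyl acetate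
Product: 5 ethyl 3-{3,5-bis[(tert-butyldimethylsilyl)oxy]phenyl}-3-oxopropanoate, via lithium enolate of ethyl acetate 4 (not isolated)
Conditions: LiN(iPr)2 (2.2 equiv), 3 (2.2 equiv), THF, −78 °C, 30 min; then 2, −78 → −20 °C, 1 h; aq NH4Cl
Reagents that add atoms: none
Why: Crossed Claisen condensation of the non-enolisable aryl ester with the pre-formed enolate 4; the β-keto ester is stored as its enolate, which prevents over-addition.

Step 3
Reactants: 5 ethyl 3-{3,5-bis[(tert-butyldimethylsilyl)oxy]phenyl}-3-oxopropanoate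
Product: 6 ethyl (3S)-3-{3,5-bis[(tert-butyldimethylsilyl)oxy]phenyl}-3-hydroxypropanoate
Conditions: RuCl(p-cymene)[(S,S)-TsDPEN] (1 mol %), HCO2H/Et3N (5:2), EtOAc, 35 °C, 16 h
Reagents that add atoms: none
Why: Noyori–Ikariya asymmetric transfer hydrogenation of an aryl ketone; the (S,S)-ligand delivers hydride to the Re face as it does for acetophenone, which gives the S benzylic alcohol that becomes C2 of the flavanone.

Step 4
Reactants: 7 2,2,6-trimethyl-4H-1,3-dioxin-4-one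
Product: 8 5-iodo-2,2,6-trimethyl-4H-1,3-dioxin-4-one
Conditions: N-iodosuccinimide (1.2 equiv), AcOH, 23 °C, dark, 12 h
Reagents that add atoms: N-iodosuccinimide, O=C1CCC(=O)N1I
Why: Electrophilic iodination at C5, the nucleophilic α-carbon of the vinylogous carbonate.

Step 5
Reactants: 8 5-iodo-2,2,6-trimethyl-4H-1,3-dioxin-4-one; 9 geranyl chloride, (2E)-1-chloro-3,7-dimethylocta-2,6-diene
Product: 12 5-[(2E)-3,7-dimethylocta-2,6-dien-1-yl]-2,2,6-trimethyl-4H-1,3-dioxin-4-one, via dioxinon-5-ylmagnesium chloride 10 (not isolated), via dioxinon-5-ylzinc chloride 11 (not isolated)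
Conditions: iPrMgCl·LiCl (1.1 equiv), THF, −30 °C, 30 min; ZnCl2 (1.2 equiv), −30 → 0 °C; then 9 (1.2 equiv), Pd(PPh3)4 (3 mol %), 0 → 23 °C, 4 h
Reagents that add atoms: none
Why: Iodine–magnesium exchange gives the alkenyl Grignard 10 (stable at −30 °C), and after transmetalation to zinc a Negishi allyl–alkenyl cross-coupling joins the less hindered allyl terminus with retention of the E olefin.

Step 6
Reactants: 12 5-[(2E)-3,7-dimethylocta-2,6-dien-1-yl]-2,2,6-trimethyl-4H-1,3-dioxin-4-one; 13 1-acetylimidazole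
Product: 15 5-[(2E)-3,7-dimethylocta-2,6-dien-1-yl]-2,2-dimethyl-6-(2-oxopropyl)-4H-1,3-dioxin-4-one, via lithium dienolate of the geranyl dioxinone 14 (not isolated)
Conditions: LiN(SiMe3)2 (2.2 equiv), THF, −78 °C, 45 min; then 13 (1.05 equiv), −78 → −40 °C, 2 h; aq NH4Cl
Reagents that add atoms: none
Why: Vinylogous (γ) Claisen acylation of dienolate 14 at its exocyclic carbon; the second equivalent of base stores the more acidic keto-dioxinone as its enolate.

Step 7
Reactants: 15 5-[(2E)-3,7-dimethylocta-2,6-dien-1-yl]-2,2-dimethyl-6-(2-oxopropyl)-4H-1,3-dioxin-4-one; 6 ethyl (3S)-3-{3,5-bis[(tert-butyldimethylsilyl)oxy]phenyl}-3-hydroxypropanoate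
Product: 18 6-{(6S)-6-{3,5-bis[(tert-butyldimethylsilyl)oxy]phenyl}-6-hydroxy-2,4-dioxohexyl}-5-[(2E)-3,7-dimethylocta-2,6-dien-1-yl]-2,2-dimethyl-4H-1,3-dioxin-4-one, via dilithium dianion of the keto-dioxinone 16 (not isolated), via lithium alkoxide of the hydroxy ester 17 (not isolated)
Conditions: 15 (1.3 equiv), LiN(iPr)2 (2.7 equiv), THF, −78 °C, 1 h; separately 6, LiN(SiMe3)2 (1.0 equiv), THF, −78 °C; combine, −78 → −20 °C, 3 h; aq NH4Cl
Reagents that add atoms: none
Why: Claisen condensation of the terminal carbanion of dianion 16 (polyanion acylation of the Harris type) with the ester, whose β-lithium alkoxide suppresses ester enolisation; the C–O bond at the stereocentre is untouched, so S is retained.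

Step 8
Reactants: 18 6-{(6S)-6-{3,5-bis[(tert-butyldimethylsilyl)oxy]phenyl}-6-hydroxy-2,4-dioxohexyl}-5-[(2E)-3,7-dimethylocta-2,6-dien-1-yl]-2,2-dimethyl-4H-1,3-dioxin-4-one
Product: 21 (2S)-2-{3,5-bis[(tert-butyldimethylsilyl)oxy]phenyl}-6-[(2E)-3,7-dimethylocta-2,6-dien-1-yl]-5,7-dihydroxy-2,3-dihydro-4H-chromen-4-one, via pyranone–dioxinone 19 (not isolated), via acylketene 20 (not isolated)
Conditions: PPTS (10 mol %), 4 Å molecular sieves, PhMe (0.005 M), 60 °C, 2 h; then 110 °C, 4 h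
Reagents that add atoms: none
Why: Proposed new method: at 60 °C the C2 hydroxyl adds to the C8a ketone and PPTS dehydrates the hemiketal to the vinylogous ester 19 (ring C; the C2–O bond is never broken, so S is retained, and O1 is now fixed on C8a, which decides 6- over 8-geranyl and removes the enol oxygen that would otherwise give a 2-pyranone); at 110 °C the dioxinone loses acetone by retro-[4+2] to acylketene 20, whose C7 enol and the ring C enol ether double bond make a dienylketene that closes by 6π electrocyclisation (C5–C4a), and enolisation gives the phloroglucinol ring A; the geranyl-bearing carbon blocks the competing aldol (resorcylate) aromatisation; closest known reaction types are the acid-catalysed cyclodehydration of δ-hydroxy-β-diketones to 2,3-dihydro-4H-pyran-4-ones, dioxinone thermolysis with ketene capture as used for resorcylates, and the dienylketene 6π closure that ends the Danheiser benzannulation.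

Step 9
Reactants: 21 (2S)-2-{3,5-bis[(tert-butyldimethylsilyl)oxy]phenyl}-6-[(2E)-3,7-dimethylocta-2,6-dien-1-yl]-5,7-dihydroxy-2,3-dihydro-4H-chromen-4-one
Product: 22 Schizolaenone C, (2S)-2-(3,5-dihydroxyphenyl)-6-[(2E)-3,7-dimethylocta-2,6-dien-1-yl]-5,7-dihydroxy-2,3-dihydro-4H-chromen-4-one
Conditions: HF·pyridine (excess), pyridine, THF, 0 → 23 °C, 6 h, polypropylene vessel
Reagents that add atoms: none
Why: Fluoride-mediated desilylation of the two aryl silyl ethers under pyridine-buffered, non-basic conditions, so the base-labile C2 stereocentre of the flavanone and the geranyl olefins are left alone.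

**Compound list**

1 | methyl 3,5-dihydroxybenzoate | COC(=O)c1cc(O)cc(O)c1 | starting material
2 | methyl 3,5-bis[(tert-butyldimethylsilyl)oxy]benzoate | COC(=O)c1cc(O[Si](C)(C)C(C)(C)C)cc(O[Si](C)(C)C(C)(C)C)c1 | intermediate
3 | ethyl acetate | CCOC(C)=O | starting material
4 | lithium enolate of ethyl acetate | [Li+].[O-]C(=C)OCC | intermediate
5 | ethyl 3-{3,5-bis[(tert-butyldimethylsilyl)oxy]phenyl}-3-oxopropanoate | CCOC(=O)CC(=O)c1cc(O[Si](C)(C)C(C)(C)C)cc(O[Si](C)(C)C(C)(C)C)c1 | intermediate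
6 | ethyl (3S)-3-{3,5-bis[(tert-butyldimethylsilyl)oxy]phenyl}-3-hydroxypropanoate | CCOC(=O)C[C@H](O)c1cc(O[Si](C)(C)C(C)(C)C)cc(O[Si](C)(C)C(C)(C)C)c1 | intermediate
7 | 2,2,6-trimethyl-4H-1,3-dioxin-4-one | CC1=CC(=O)OC(C)(C)O1 | starting material
8 | 5-iodo-2,2,6-trimethyl-4H-1,3-dioxin-4-one | CC1=C(I)C(=O)OC(C)(C)O1 | intermediate
9 | geranyl chloride, (2E)-1-chloro-3,7-dimethylocta-2,6-diene | CC(C)=CCC/C(C)=C/CCl | starting material
10 | chloro(2,2,6-trimethyl-4-oxo-4H-1,3-dioxin-5-yl)magnesium | CC1=C([Mg]Cl)C(=O)OC(C)(C)O1 | intermediate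
11 | chloro(2,2,6-trimethyl-4-oxo-4H-1,3-dioxin-5-yl)zinc | CC1=C([Zn]Cl)C(=O)OC(C)(C)O1 | intermediate
12 | 5-[(2E)-3,7-dimethylocta-2,6-dien-1-yl]-2,2,6-trimethyl-4H-1,3-dioxin-4-one | CC1=C(C/C=C(\C)CCC=C(C)C)C(=O)OC(C)(C)O1 | intermediate
13 | 1-acetylimidazole | CC(=O)n1ccnc1 | starting material
14 | lithium dienolate of 12 (6-methylene-1,3-dioxin-4-olate) | [Li+].C=C1OC(C)(C)OC([O-])=C1C/C=C(\C)CCC=C(C)C | intermediate
15 | 5-[(2E)-3,7-dimethylocta-2,6-dien-1-yl]-2,2-dimethyl-6-(2-oxopropyl)-4H-1,3-dioxin-4-one | CC(=O)CC1=C(C/C=C(\C)CCC=C(C)C)C(=O)OC(C)(C)O1 | intermediate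
16 | dilithium dianion of 15 (bis-enolate, terminal carbon nucleophilic) | [Li+].[Li+].C=C([O-])C=C1OC(C)(C)OC([O-])=C1C/C=C(\C)CCC=C(C)C | intermediate
17 | lithium alkoxide of 6, (S) | [Li+].CCOC(=O)C[C@H]([O-])c1cc(O[Si](C)(C)C(C)(C)C)cc(O[Si](C)(C)C(C)(C)C)c1 | intermediate
18 | 6-{(6S)-6-{3,5-bis[(tert-butyldimethylsilyl)oxy]phenyl}-6-hydroxy-2,4-dioxohexyl}-5-[(2E)-3,7-dimethylocta-2,6-dien-1-yl]-2,2-dimethyl-4H-1,3-dioxin-4-one | CC(C)=CCC/C(C)=C/CC1=C(CC(=O)CC(=O)C[C@H](O)c2cc(O[Si](C)(C)C(C)(C)C)cc(O[Si](C)(C)C(C)(C)C)c2)OC(C)(C)OC1=O | intermediate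
19 | (2S)-2-{3,5-bis[(tert-butyldimethylsilyl)oxy]phenyl}-6-({5-[(2E)-3,7-dimethylocta-2,6-dien-1-yl]-2,2-dimethyl-4-oxo-4H-1,3-dioxin-6-yl}methyl)-2,3-dihydro-4H-pyran-4-one | CC(C)=CCC/C(C)=C/CC1=C(CC2=CC(=O)C[C@@H](c3cc(O[Si](C)(C)C(C)(C)C)cc(O[Si](C)(C)C(C)(C)C)c3)O2)OC(C)(C)OC1=O | intermediate
20 | acylketene, 4-{(2S)-2-{3,5-bis[(tert-butyldimethylsilyl)oxy]phenyl}-4-oxo-3,4-dihydro-2H-pyran-6-yl}-2-[(2E)-3,7-dimethylocta-2,6-dien-1-yl]-3-oxobut-1-en-1-one | O=C=C(C/C=C(\C)CCC=C(C)C)C(=O)CC1=CC(=O)C[C@@H](c2cc(O[Si](C)(C)C(C)(C)C)cc(O[Si](C)(C)C(C)(C)C)c2)O1 | intermediate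
21 | (2S)-2-{3,5-bis[(tert-butyldimethylsilyl)oxy]phenyl}-6-[(2E)-3,7-dimethylocta-2,6-dien-1-yl]-5,7-dihydroxy-2,3-dihydro-4H-chromen-4-one | CC(C)=CCC/C(C)=C/Cc1c(O)cc2c(c1O)C(=O)C[C@@H](c1cc(O[Si](C)(C)C(C)(C)C)cc(O[Si](C)(C)C(C)(C)C)c1)O2 | intermediate
22 | Schizolaenone C, (2S)-2-(3,5-dihydroxyphenyl)-6-[(2E)-3,7-dimethylocta-2,6-dien-1-yl]-5,7-dihydroxy-2,3-dihydro-4H-chromen-4-one | CC(C)=CCC/C(C)=C/Cc1c(O)cc2c(c1O)C(=O)C[C@@H](c1cc(O)cc(O)c1)O2 | target

**Step count**

Total: 9 steps. Longest linear sequence: 6 steps (7 → 8 → 12 → 15 → 18 → 21 → 22; the branch 1 → 2 → 5 → 6 → 18 → 21 → 22 is equally long).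

**Three steps most likely to fail**

Step 8 (cyclodehydration, then ketene 6π closure). The ketene may dimerise or be captured by a phenol instead of closing onto C4a, and the new ortho-geranyl phenol is exposed to warm PPTS. The fallback sets out from 18 and comes back at 21. Camphorsulfonic acid (5 mol %) in CH2Cl2 at 23 °C gives 19, which is now isolated. Heating 19 in PhMe with MeOH (20 equiv) at 110 °C traps the ketene as methyl 4-{(2S)-2-{3,5-bis[(tert-butyldimethylsilyl)oxy]phenyl}-4-oxo-3,4-dihydro-2H-pyran-6-yl}-2-[(2E)-3,7-dimethylocta-2,6-dien-1-yl]-3-oxobutanoate F1. Mg(OMe)2 in MeOH/THF at 23 °C then closes ring A by a magnesium-templated Dieckmann-type C-acylation of C4a, and enolisation gives 21. The two rings are then made in separate operations and ring A by an ionic instead of a pericyclic closure; the cost is brief exposure of the C2 centre to mild base.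

Step 7 (dianion acylation with the β-alkoxido ester). The ester may be enolised or react too slowly. The fallback sets out from 6 and 15 and comes back at 18, making the C4–C4a bond by aldol addition and oxidation instead of acylation. 6 is silylated (Et3SiCl, imidazole, CH2Cl2) to ethyl (3S)-3-{3,5-bis[(tert-butyldimethylsilyl)oxy]phenyl}-3-(triethylsilyloxy)propanoate F2. F2 is reduced with iBu2AlH (CH2Cl2, −78 °C) to (3S)-3-{3,5-bis[(tert-butyldimethylsilyl)oxy]phenyl}-3-(triethylsilyloxy)propanal F3. F3 is added at −78 °C to dianion 16 made from 15, giving 6-{(6S)-6-{3,5-bis[(tert-butyldimethylsilyl)oxy]phenyl}-4-hydroxy-2-oxo-6-(triethylsilyloxy)hexyl}-5-[(2E)-3,7-dimethylocta-2,6-dien-1-yl]-2,2-dimethyl-4H-1,3-dioxin-4-one F4 as a mixture at the new carbinol. Dess–Martin periodinane oxidises F4 to the triethylsilyl ether of 18 F5, and AcOH/THF/H2O at 23 °C removes the triethylsilyl group (aryl silyl ethers stay) to return 18.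

Step 5 (Mg/Zn/Pd geranylation of 8). The magnesiated dioxinone may decompose, or the allyl partner may scramble its geometry or couple at the wrong terminus. The fallback sets out from 9 and comes back at 12, building the dioxinone ring around a carbon that already carries the geranyl group. Commercial tert-butyl acetoacetate is C-alkylated with 9 (NaH, NaI cat., THF, 0 → 23 °C) to tert-butyl (4E)-2-acetyl-5,9-dimethyldeca-4,8-dienoate F6. F6 is condensed with acetone (Ac2O, cat. H2SO4, −10 °C, short reaction time) to 12; the cost is brief cold-acid exposure of the geranyl olefins.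

Further compounds
F1 | step 8 | methyl 4-{(2S)-2-{3,5-bis[(tert-butyldimethylsilyl)oxy]phenyl}-4-oxo-3,4-dihydro-2H-pyran-6-yl}-2-[(2E)-3,7-dimethylocta-2,6-dien-1-yl]-3-oxobutanoate | COC(=O)C(C/C=C(\C)CCC=C(C)C)C(=O)CC1=CC(=O)C[C@@H](c2cc(O[Si](C)(C)C(C)(C)C)cc(O[Si](C)(C)C(C)(C)C)c2)O1
F2 | step 7 | ethyl (3S)-3-{3,5-bis[(tert-butyldimethylsilyl)oxy]phenyl}-3-(triethylsilyloxy)propanoate | CCOC(=O)C[C@H](O[Si](CC)(CC)CC)c1cc(O[Si](C)(C)C(C)(C)C)cc(O[Si](C)(C)C(C)(C)C)c1
F3 | step 7 | (3S)-3-{3,5-bis[(tert-butyldimethylsilyl)oxy]phenyl}-3-(triethylsilyloxy)propanal | O=CC[C@H](O[Si](CC)(CC)CC)c1cc(O[Si](C)(C)C(C)(C)C)cc(O[Si](C)(C)C(C)(C)C)c1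
F4 | step 7 | 6-{(6S)-6-{3,5-bis[(tert-butyldimethylsilyl)oxy]phenyl}-4-hydroxy-2-oxo-6-(triethylsilyloxy)hexyl}-5-[(2E)-3,7-dimethylocta-2,6-dien-1-yl]-2,2-dimethyl-4H-1,3-dioxin-4-one | CC1(C)OC(CC(=O)CC(O)C[C@H](O[Si](CC)(CC)CC)c2cc(O[Si](C)(C)C(C)(C)C)cc(O[Si](C)(C)C(C)(C)C)c2)=C(C/C=C(\C)CCC=C(C)C)C(=O)O1
F5 | step 7 | 6-{(6S)-6-{3,5-bis[(tert-butyldimethylsilyl)oxy]phenyl}-2,4-dioxo-6-(triethylsilyloxy)hexyl}-5-[(2E)-3,7-dimethylocta-2,6-dien-1-yl]-2,2-dimethyl-4H-1,3-dioxin-4-one | CC1(C)OC(CC(=O)CC(=O)C[C@H](O[Si](CC)(CC)CC)c2cc(O[Si](C)(C)C(C)(C)C)cc(O[Si](C)(C)C(C)(C)C)c2)=C(C/C=C(\C)CCC=C(C)C)C(=O)O1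
F6 | step 5 | tert-butyl (4E)-2-acetyl-5,9-dimethyldeca-4,8-dienoate | CC(=O)C(C/C=C(\C)CCC=C(C)C)C(=O)OC(C)(C)C
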